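In a one-step world with excess reagent, substrate decays exponentially and target climbs to full yield, so one rate constant describes a flask. These runs are less simple.

| flask | substrate | reagent in the second phase | remark | time | volume of the second phase over the first |
|---|---|---|---|---|---|
| autumn | 0.093 M | 1.2 equiv | run made earlier |  |  |
| summer | 0.093 M | 1.9 equiv | run made earlier |  |  |
| dawn | 0.19 M | 2.5 equiv | run made earlier |  |  |
| flask | 0.093 M | 2.50 equiv |  | 2.0 min | 0.50 |

| run | time / s | target / % |
|---|---|---|
| autumn | 10.0 | 22 |
| autumn | 20.0 | 33 |
| autumn | 30.0 | 39 |
| autumn | 40.0 | 42 |
| autumn | 50.0 | 47 |
| autumn | 60.0 | 47 |
| autumn | 80.0 | 52 |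
| summer | 10.0 | 31 |
| summer | 12.0 | 35 |
| summer | 20.0 | 44 |
| summer | 30.0 | 54 |
| summer | 50.0 | 58 |
| summer | 80.0 | 63 |
| dawn | 10.0 | 62 |
| dawn | 20.0 | 70 |
| dawn | 30.0 | 69 |
| dawn | 50.0 | 67 |
| dawn | 80.0 | 69 |

(each reading ± 2 percentage points)

- in the second phase: reagent in the second phase; everything else is in the first
- charges count per volume of the first phase; a concentration in a rate is the amount of a species over the volume of its own phase; every rate counts per litre of the first phase
- what was read earlier has a scatter of 2 percentage points, one standard deviation
- the earlier runs hold the two phases in the same ratio of volumes as the flask asked about

- amber: doubling the transfer coefficient of the reagent in the second phase, all else as stated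
- violet: doubling the amount of reagent in the second phase, all else as stated

1. amount of target at 2.0 min, in percent of the substrate charged
2. the change that raises the amount of target at 2.0 min, in percent of the substrate charged most ("none" if none brings more than 2 percentage points) (amber / violet / none)
3. amount of target at 2.0 min, in percent of the substrate charged, after violet

The dawn run stopped short. I averaged its last four readings:

ceiling = 68.8%

I took this as the ceiling of target at 2.5 equiv, the equivalents of the flask. The autumn and summer runs were still climbing at their last readings, so I read no lower ceiling from them. Below the ceiling I treated the climb as pseudo-first-order, with the rate constant proportional to the reagent charged. The first summer reading gives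

rate constant = ln(1 / (1 − target / ceiling)) / time = 0.0599 /s

The first autumn reading gives 0.0386 /s. So summer ran 1.55 times as fast on 1.58 times the equivalents, which supports the proportion. Scaling summer to the flask, at the same substrate concentration:

rate constant = 0.0789 /s

half-time = ln(2) / rate constant = 8.79 s

This is the approach half-time, the time in which the gap between target and ceiling halves. It marks the crossing: a reading within a few half-times still lies below the ceiling, and a reading far beyond them lies at it. The flask's 2.0 min is 13.7 half-times, so I expected 68.8% of target. By the proportion, violet shortens the half-time to 4.39 s in a flask I reckoned to be at its ceiling already, and I took amber as a change of speed too. Assuming the ceiling holds at doubled equivalents, I expected neither change to bring more than the 2 percentage points margin.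

The forecast gave 69%, violet and 82% after violet, holding that “this looks like an equilibrium, not slow kinetics”, and it differs from my reckoning on violet, where I kept 68.8%.

The simulation ran this scheme:

    substrate → decomposition product (k = 1.50 × 10⁻⁵ /s)
    substrate + reagent in the reaction phase → target (k = 0.440 /M/s)
    reagent in the reaction phase ⇌ reagent in the second phase, rate k3*([reagent in the reaction phase] - [reagent in the second phase]/K3) per volume of the first phase (partition coefficient = 0.600, kL = 0.340 /s)
    target ⇌ isomer of the product (K = 0.420, k = 0.0340 /s)
    reagent in the reaction phase → decomposed reagent (k = 0.0110 /s)

The flask held 69.0% of target at 2.00 min, beside 28.8% of isomer of the product. Violet brought it to 70.4%, a gain of 1.4 points, less than the 2 points margin, and amber gained 0.011 points, so the answer is none. The neighbouring flask, the same charge read at 30 s, stands 3.41 half-times in, with the gap still open. The reckoning gives it 62.3% of target, and it held 59.7%.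

The runs stem from a simulated flask for an exercise, noise included.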